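The numbers of this flask are made up.

We want to know how much target and crystals together this flask holds at the end, and which change raises that amount most.

substrate 1.0 M; reagent in the second phase 0.900 M; protic impurity 0.100 M; time 50 s; volume of the second phase over the first 2.0

    reagent in the reaction phase + target → over-reacted product (k1 = 0.473 L mol⁻¹ s⁻¹)
    reagent in the reaction phase ⇌ reagent in the second phase, rate k2*([reagent in the reaction phase] - [reagent in the second phase]/K2) per volume of the first phase (K2 = 1.5, k2 = 0.901 s⁻¹)
    target ⇌ isomer of the product (K3 = 2.9, k3 = 0.0173 s⁻¹)
    reagent in the reaction phase + protic impurity → quenched reagent (k4 = 4.59 L mol⁻¹ s⁻¹)
    crystals ⇌ target, rate k5*(cs5 - [target]) while solid is left; crystals form when [target] > cs5 (cs5 = 20 mM, k5 = 0.396 s⁻¹)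
    substrate + reagent in the reaction phase → target (k6 = 1.04 L mol⁻¹ s⁻¹)

- the target and crystals together standing at 50 s, as a percentage of the substrate charged
- concentration of target in solution at 25 s, in percent of saturation
- the change that raises the amount of target and crystals together at 50 s, in percent of the substrate charged most ("none" if none brings more than 2 percentage points) (birch / alder / maple / elm / none)
- amount of target and crystals together at 50 s, in percent of the substrate charged, after alder

- birch: doubling the amount of reagent in the second phase, all else as stated
- alder: doubling the transfer coefficient of step 2, all else as stated
- maple: doubling the solubility in step 5, all else as stated
- elm: doubling the dissolution coefficient of step 5, all else as stated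

Two customers of the reagent in the reaction phase are substrate and protic impurity. Each falls at its own constant times its own concentration times the same reagent concentration. If we divide one rate by the other, the reagent level and the time both drop out, however the transfer feeds the reaction phase. Let a be the fraction of charged substrate still there and h the same fraction for the impurity. Then h = aⁿ, where n is the competition exponent, a selectivity factor: the impurity's rate constant over the substrate's, n = 4.41. The impurity constant is the greater. Let R be the rate on substrate over the rate on impurity at one moment; at the start it is 2.27. We reckon three moments:

- a = 1: h = 1, R = 2.27
- a = 0.7: h = 20.7 %, R = 7.66
- a = 0.5: h = 4.70 %, R = 24.1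

The first row says the impurity takes 30.6 % of the reagent going to these two customers. The second row shows that share already down to 11.5 %, and the third shows 3.98 %, so the comparison drifts quickly towards the substrate.

The reagent is the limiting reagent, so we next ask what the impurity costs in the end. Taking its whole charge from the reagent leaves a budget of 80.0 % of the substrate charged, which is less than the 90.0 % the bare charges allow. That charge is fair, because at that conversion h is 0.0827 %, so nearly all of the impurity has gone. Our reckoning stops here: we expect target and crystals below 80.0 %, by an over-reaction and isomer loss we have not reckoned, and saturation lies outside it. Birch raises the reagent left after the impurity to 170 % of the substrate, so we pick birch. Alder, maple and elm leave the budget as it is.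

The forecast gives 67 % for target and crystals together, 150 % of saturation at 25.0 s, birch as the best change and 66.5 % after alder, on the ground that “Reagent is the limit”.

The simulation gives 64.8 % for target and crystals together, 171 % of saturation at 25.0 s, birch as the best change, worth 9.6 percentage points, and 64.2 % after alder. The forecast's saturation lies 21 points low.

In this flask, 26.5 % of substrate at 50.0 s gives h = 0.286 %, and the impurity reads 0.284 %. A neighbouring flask holds 2.5 M of substrate, other charges unchanged, so its R starts at 5.66 with the same n. At 50.0 s its substrate stands at 68.2 %, which gives h = 18.5 %. That neighbouring flask reads 18.5 % of its impurity charge, and its target and crystals together stand at 29.2 % of its substrate charge.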